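**Strategy**

The quinone ring (ring A) is disconnected across its C2=C3 bond. The route exploits that C3 sits alpha to the C4 carbonyl, so it can act as a methyl ketone enolate carbon, while C1–C2 can enter as an aryl alkyne that already carries the complete (R)-configured side chain on C2. The precursor is an ortho-alkynyl acetophenone built on a bis(methoxymethyl)-protected hydroquinone (ring B). In one operation a base-induced 6-endo-dig carbocyclization forms the C2–C3 bond, closes ring A and aromatizes it to a 1-naphthol. Oxygenation at C1, acetal removal and a Steglich esterification then complete the target.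

Key step: step 7

Remark: atoms are numbered as in the 1,4-naphthoquinone (C1 and C4 carbonyl carbons, C2 bearing the side chain, C3–H, C5 and C8 bearing the hydroxyls). The 5,8-dihydroxy-1,4-naphthoquinone core is a pair of rapidly interconverting tautomers, so only the combined oxidation level of the two rings has to be set.

**Route**

Step 1
Reactants: 1 2-bromobenzene-1,4-diol
Product: 2 2-bromo-1,4-bis(methoxymethoxy)benzene
Conditions: NaH, MOMCl, DMF, 0 °C → rt
Reagents that add atoms: chloromethyl methyl ether, COCCl
Why: Williamson ether synthesis on both phenoxides should give the bis-acetal, which shields ring B from bases and organometallics and can later be removed with dilute acid.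

Step 2
Reactants: 2 2-bromo-1,4-bis(methoxymethoxy)benzene; 3 N-methoxy-N-methylacetamide
Product: 5 1-[2-bromo-3,6-bis(methoxymethoxy)phenyl]ethan-1-one, via aryllithium 4 (not isolated)
Conditions: LiN(iPr)2 (LDA, commercial solution), THF, −78 °C; then 3, −78 → −40 °C; AcOH quench
Reagents that add atoms: none
Why: Directed ortho-metalation should take place at the C–H flanked by bromine and a methoxymethoxy group, the most acidic site, without bromine–lithium exchange, and the Weinreb ketone synthesis should stop at the methyl ketone.

Step 3
Reactants: 6 4-methylpent-3-enoic acid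
Product: 8 N-methoxy-N,4-dimethylpent-3-enamide, via acyl imidazole 7 (not isolated)
Conditions: CDI, CH2Cl2, rt; then MeNH(OMe)·HCl, rt
Reagents that add atoms: N,O-dimethylhydroxylamine hydrochloride, Cl.CNOC
Why: Amide coupling through the acyl imidazole is near-neutral and should leave the easily migrating β,γ-double bond in place.

Step 4
Reactants: 8 N-methoxy-N,4-dimethylpent-3-enamide; 9 ethynyltrimethylsilane
Product: 11 6-methyl-1-(trimethylsilyl)hept-5-en-1-yn-3-one, via lithium trimethylsilylacetylide 10 (not isolated)
Conditions: n-BuLi, THF, −78 °C; then 8, −78 → 0 °C; AcOH quench at −78 °C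
Reagents that add atoms: none
Why: In this Weinreb ketone synthesis the weakly basic acetylide should add once to the amide, and the cold acidic quench should release the ynone before the liberated hydroxylamine can add to it or the olefin can move into conjugation.

Step 5
Reactants: 11 6-methyl-1-(trimethylsilyl)hept-5-en-1-yn-3-one
Product: 13 (3R)-6-methylhept-5-en-1-yn-3-ol, via silylated (R)-alkynol 12 (not isolated)
Conditions: Ru[(R,R)-TsDPEN](p-cymene) (preformed amido complex, 1 mol %), iPrOH, rt; evaporate; then K2CO3, MeOH, rt
Reagents that add atoms: none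
Why: Noyori asymmetric transfer hydrogenation of the acetylenic ketone, with the alkynyl group taking the place of the aryl group in the six-membered hydride-transfer transition state, should set the (R)-carbinol with the (R,R)-catalyst by analogy with aryl ketones, and methanolysis should then remove only the alkynyl silyl group.

Step 6
Reactants: 5 1-[2-bromo-3,6-bis(methoxymethoxy)phenyl]ethan-1-one; 13 (3R)-6-methylhept-5-en-1-yn-3-ol
Product: 14 1-{2-[(3R)-3-hydroxy-6-methylhept-5-en-1-yn-1-yl]-3,6-bis(methoxymethoxy)phenyl}ethan-1-one
Conditions: PdCl2(PPh3)2 (5 mol %), CuI (10 mol %), Et3N, DMF, 60 °C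
Reagents that add atoms: none
Why: Sonogashira coupling should proceed because the ortho acetyl group assists oxidative addition into the C–Br bond, while the free propargylic alcohol, the ketone and the acetals are inert, so the stereocenter is carried over unchanged.

Step 7
Reactants: 14 1-{2-[(3R)-3-hydroxy-6-methylhept-5-en-1-yn-1-yl]-3,6-bis(methoxymethoxy)phenyl}ethan-1-one
Product: 16 3-[(1R)-1-hydroxy-4-methylpent-3-en-1-yl]-5,8-bis(methoxymethoxy)naphthalen-1-ol, via dipotassium alkoxide-enolate 15 (not isolated)
Conditions: KN(SiMe3)2 (2.2 equiv), toluene/THF, −78 → 0 °C; AcOH quench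
Reagents that add atoms: none
Why: KN(SiMe3)2 should deprotonate the hydroxyl and the acetyl methyl group, and the enolate carbon (later C3) should add anti to the distal alkyne carbon that bears the side chain (later C2); the vinyl anion at C1 is then protonated and the resulting ketone tautomerizes to the potassium 1-naphthoxide, so aromatization makes the closure irreversible. The closest known reaction type is the base-mediated carbocyclization of ortho-alkynyl aryl methyl ketones to 3-substituted 1-naphthols. Ring A closes in the 6-endo-dig mode. No new stereocenter is formed, and the existing carbinol center should survive because its C–H is not acidic and an allene cannot form inside the new ring. The step needs carbon attack at the distal alkyne carbon and not 5-exo attack at the proximal carbon or attack through the enolate oxygen; the rigid ortho-phenylene tether allows a workable attack angle only at the distal carbon, and only the C-cyclized product can reach the aromatic naphthoxide sink.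

Step 8
Reactants: 16 3-[(1R)-1-hydroxy-4-methylpent-3-en-1-yl]-5,8-bis(methoxymethoxy)naphthalen-1-ol
Product: 17 2-[(1R)-1-hydroxy-4-methylpent-3-en-1-yl]-5,8-bis(methoxymethoxy)naphthalene-1,4-dione
Conditions: Co(salen) (10 mol %), O2 (1 atm), MeCN, rt
Reagents that add atoms: dioxygen, O=O
Why: Cobalt-catalysed aerobic phenol-to-para-quinone oxidation of the electron-rich 1-naphthol, whose para position (C1) is free, should install the second carbonyl without touching the trisubstituted olefin, the secondary alcohol or the acetals.

Step 9
Reactants: 17 2-[(1R)-1-hydroxy-4-methylpent-3-en-1-yl]-5,8-bis(methoxymethoxy)naphthalene-1,4-dione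
Product: 18 (R)-shikonin, 5,8-dihydroxy-2-[(1R)-1-hydroxy-4-methylpent-3-en-1-yl]naphthalene-1,4-dione
Conditions: HCl (0.5 M in MeOH), CH2Cl2, 0 °C → rt
Reagents that add atoms: none
Why: Acid-catalysed acetal cleavage (transacetalization to methanol) of the aryl methoxymethyl ethers peri to the quinone carbonyls should be fast under dilute acid that neither protonates the trisubstituted olefin nor ionizes the carbinol next to the electron-poor quinone.

Step 10
Reactants: 18 (R)-shikonin; 19 3-methylbut-2-enoic acid
Product: 20 (1R)-1-(5,8-dihydroxy-1,4-dioxo-1,4-dihydronaphthalen-2-yl)-4-methylpent-3-en-1-yl 3-methylbut-2-enoate (target)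
Conditions: DCC, DMAP (cat.), CH2Cl2, 0 °C → rt
Reagents that add atoms: none
Why: Steglich esterification should acylate only the side-chain hydroxyl, with retention at the carbinol carbon, because both phenols are held in strong hydrogen bonds to the peri carbonyl groups.

**Compound list**

1 | 2-bromobenzene-1,4-diol | Oc1ccc(O)c(Br)c1 | starting material
2 | 2-bromo-1,4-bis(methoxymethoxy)benzene | COCOc1ccc(OCOC)c(Br)c1 | intermediate
3 | N-methoxy-N-methylacetamide | CC(=O)N(C)OC | starting material
4 | [2-bromo-3,6-bis(methoxymethoxy)phenyl]lithium | [Li]c1c(Br)c(OCOC)ccc1OCOC | intermediate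
5 | 1-[2-bromo-3,6-bis(methoxymethoxy)phenyl]ethan-1-one | CC(=O)c1c(Br)c(OCOC)ccc1OCOC | intermediate
6 | 4-methylpent-3-enoic acid | CC(C)=CCC(=O)O | starting material
7 | 1-(1H-imidazol-1-yl)-4-methylpent-3-en-1-one | CC(C)=CCC(=O)n1ccnc1 | intermediate
8 | N-methoxy-N,4-dimethylpent-3-enamide | CC(C)=CCC(=O)N(C)OC | intermediate
9 | ethynyltrimethylsilane | C#C[Si](C)(C)C | starting material
10 | lithium (trimethylsilyl)acetylide | [Li]C#C[Si](C)(C)C | intermediate
11 | 6-methyl-1-(trimethylsilyl)hept-5-en-1-yn-3-one | CC(C)=CCC(=O)C#C[Si](C)(C)C | intermediate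
12 | (3R)-6-methyl-1-(trimethylsilyl)hept-5-en-1-yn-3-ol | CC(C)=CC[C@@H](O)C#C[Si](C)(C)C | intermediate
13 | (3R)-6-methylhept-5-en-1-yn-3-ol | CC(C)=CC[C@@H](O)C#C | intermediate
14 | 1-{2-[(3R)-3-hydroxy-6-methylhept-5-en-1-yn-1-yl]-3,6-bis(methoxymethoxy)phenyl}ethan-1-one | CC(C)=CC[C@@H](O)C#Cc1c(OCOC)ccc(OCOC)c1C(C)=O | intermediate
15 | dipotassium salt of 14 (side-chain alkoxide and methyl ketone enolate) | CC(C)=CC[C@@H]([O-])C#Cc1c(OCOC)ccc(OCOC)c1C(=C)[O-].[K+].[K+] | intermediate
16 | 3-[(1R)-1-hydroxy-4-methylpent-3-en-1-yl]-5,8-bis(methoxymethoxy)naphthalen-1-ol | CC(C)=CC[C@@H](O)c1cc(O)c2c(OCOC)ccc(OCOC)c2c1 | intermediate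
17 | 2-[(1R)-1-hydroxy-4-methylpent-3-en-1-yl]-5,8-bis(methoxymethoxy)naphthalene-1,4-dione | CC(C)=CC[C@@H](O)C1=CC(=O)c2c(OCOC)ccc(OCOC)c2C1=O | intermediate
18 | (R)-shikonin, 5,8-dihydroxy-2-[(1R)-1-hydroxy-4-methylpent-3-en-1-yl]naphthalene-1,4-dione | CC(C)=CC[C@@H](O)C1=CC(=O)c2c(O)ccc(O)c2C1=O | intermediate
19 | 3-methylbut-2-enoic acid | CC(C)=CC(=O)O | starting material
20 | (1R)-1-(5,8-dihydroxy-1,4-dioxo-1,4-dihydronaphthalen-2-yl)-4-methylpent-3-en-1-yl 3-methylbut-2-enoate | CC(C)=CC[C@@H](OC(=O)C=C(C)C)C1=CC(=O)c2c(O)ccc(O)c2C1=O | target

**Step count and risks**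

Total step count: 10 (steps 1–2 make the arene fragment, steps 3–5 the alkynol fragment, steps 6–10 join and finish).
Longest linear sequence: 8 steps (steps 3, 4, 5, 6, 7, 8, 9, 10, from 4-methylpent-3-enoic acid).

Steps most likely to fail:

Step 7 (key step). The enolate may close through its oxygen or in the 5-exo mode, or the potassium alkoxide next to the alkyne may slow the attack enough for intermolecular condensation to compete. The fallback closes the same bond under electrophilic instead of anionic activation. Setting out from 14, TBSOTf and Et3N in CH2Cl2 at 0 °C silylate the hydroxyl group and convert the methyl ketone into its silyl enol ether, the bis-silyl compound F1. AuCl(PPh3)/AgOTf (5 mol %) in CH2Cl2 at rt then activates the alkyne as a π-complex of monovalent gold for 6-endo-dig attack by the enol ether carbon, and proton loss with protodeauration should give the naphthyl silyl ether F2. Bu4NF in THF removes both silyl groups and the route is rejoined at 16.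

Step 2. The ortho-bromo aryllithium 4 may lose LiBr (aryne formation) or be protonated by the acetamide before it is acylated. The fallback replaces the acylation by addition and oxidation. Setting out from 2, the lithiated species 4 is trapped at −78 °C with acetaldehyde, a much faster electrophile, to give the secondary benzylic alcohol F3. Dess–Martin periodinane in CH2Cl2 then oxidizes this to the ketone, and the route is rejoined at 5.

Step 10. Chemoselectivity may be lost through acylation of a phenolic hydroxyl, or the activated acid may rearrange to the N-acylurea faster than the hindered carbinol is acylated. The fallback exchanges the order of the last two operations. Setting out from 17, whose only free hydroxyl is the carbinol, DCC/DMAP esterification with 19 in CH2Cl2 gives the bis(methoxymethyl) ester F4. Brief treatment with HCl in MeOH/CH2Cl2 at 0 °C then removes both acetals and the route is rejoined at 20.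

Further compounds
F1 | step 7 | tert-butyl({1-[2-((3R)-3-{[tert-butyl(dimethyl)silyl]oxy}-6-methylhept-5-en-1-yn-1-yl)-3,6-bis(methoxymethoxy)phenyl]ethenyl}oxy)dimethylsilane | CC(C)=CC[C@@H](O[Si](C)(C)C(C)(C)C)C#Cc1c(OCOC)ccc(OCOC)c1C(=C)O[Si](C)(C)C(C)(C)C
F2 | step 7 | tert-butyl{[3-((1R)-1-{[tert-butyl(dimethyl)silyl]oxy}-4-methylpent-3-en-1-yl)-5,8-bis(methoxymethoxy)naphthalen-1-yl]oxy}dimethylsilane | CC(C)=CC[C@@H](O[Si](C)(C)C(C)(C)C)c1cc(O[Si](C)(C)C(C)(C)C)c2c(OCOC)ccc(OCOC)c2c1
F3 | step 2 | 1-[2-bromo-3,6-bis(methoxymethoxy)phenyl]ethan-1-ol (racemic) | CC(O)c1c(Br)c(OCOC)ccc1OCOC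
F4 | step 10 | (1R)-1-[5,8-bis(methoxymethoxy)-1,4-dioxo-1,4-dihydronaphthalen-2-yl]-4-methylpent-3-en-1-yl 3-methylbut-2-enoate | CC(C)=CC[C@@H](OC(=O)C=C(C)C)C1=CC(=O)c2c(OCOC)ccc(OCOC)c2C1=O
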